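The gamma run carries the charges of autumn. Its links read 37.2% at 0.333 h and fade to 18.0% at 4.00 h, and the beta and theta runs, richer in second end groups, fade as well. The steps thought possible are decomposition of second end groups, quenching of first end groups by protic impurity, and the reversible joining of first and second end groups to links and by-product.

| flask | first end groups | second end groups | protic impurity | remark | time |
|---|---|---|---|---|---|
| gamma | 0.10 M | 0.90 equiv | 0.050 M | run made earlier |  |
| beta | 0.10 M | 1.3 equiv | 0.050 M | run made earlier |  |
| theta | 0.10 M | 2 equiv | 0.050 M | run made earlier |  |
| epsilon | 0.20 M | 0.90 equiv | 0.050 M | run made earlier |  |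
| midnight | 0.10 M (fed, over 2.5 h) | 0.900 equiv | 0.0500 M | all else is in the flask from the start; the feed brings no volume worth counting | 4.0 h |
| autumn | 0.10 M | 0.900 equiv | 0.0500 M | everything together at the start | 4.0 h |
| summer | 0.10 M (fed, over 15 min) | 0.900 equiv | 0.0500 M | all else is in the flask from the start; the feed brings no volume worth counting | 4.0 h |
| winter | 0.10 M | 0.900 equiv (in portions, 2, over 2.5 h) | 0.0500 M | first portion at the start, last at 2.5 h | 4.0 h |
| spring | 0.10 M | 0.900 equiv (fed, over 2.5 h) | 0.0500 M | all else is in the flask from the start; the feed brings no volume worth counting | 4.0 h |

- gamma (time / h: links / %): 0.333: 37.2; 0.500: 36.6; 0.833: 33.7; 1.33: 32.3; 2.50: 25.2; 4.00: 18.0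
- beta (time / h: links / %): 0.333: 43.6; 1.00: 36.0; 1.50: 33.3; 2.50: 27.0; 4.00: 21.1; 5.00: 18.2
- theta (time / h: links / %): 0.833: 41.5; 1.50: 36.2; 2.50: 32.9; 3.00: 27.8; 4.00: 23.6; 5.00: 20.1
- epsilon (time / h: links / %): 0.417: 47.9; 1.33: 39.1; 2.00: 37.1; 3.00: 32.3; 5.00: 24.3

(readings scatter by 1 percentage point)

- steps thought possible: second end groups -> decomposed reagent; first end groups + protic impurity -> quenched substrate; first end groups + second end groups <-> links + by-product

* the flask that comes out highest in amount of links, in percent of the first end groups charged, or "all alike" when all lie within 1.5 percentage points (midnight / autumn / summer / winter / spring / all alike)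
* links at the end, in percent of the first end groups charged, midnight
* links at the end, in percent of the first end groups charged, autumn
* links at the end, in percent of the first end groups charged, summer
* links at the end, in percent of the first end groups charged, winter
* links at the end, in percent of the first end groups charged, spring

Protic impurity can claim half of the first end groups. If the remainder stands in equilibrium with links, and free first end groups are taken as steady, which is a rough assumption, free second end groups go as the square of the link fraction, with links as the resting state of the reagent. Decomposition then removes links at a rate in that square, so on this assumption the reciprocal of the link fraction climbs roughly on a straight line, and a chord across the readings gives its mean slope. From second to last reading, gamma gives 0.807 h⁻¹, beta 0.679 h⁻¹ and theta 0.632 h⁻¹; epsilon, with another charge, stays out. Their mean, 0.706 h⁻¹, is the fade slope, the hourly rise of the reciprocal of the link fraction.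

In an own reckoning, separate from the forecast, gamma's reading at 0.500 h carried along this line puts autumn at 19.2%. Winter, if its last portion at 2.5 h restores gamma's first reading, ends at 26.7%, above autumn.

The forecast names winter, with midnight 20%, autumn 18.3%, summer 18%, winter 26% and spring 25%, on the ground that “late reagent is preserved”.

Winter comes out highest at 27.2%, with spring 25.6%, autumn 19.5%, summer 19.3% and midnight 14.2%.

    second end groups → decomposed reagent (k = 0.0180 min⁻¹)
    first end groups + protic impurity → quenched substrate (k = 12.0 M⁻¹ min⁻¹)
    first end groups + second end groups ⇌ links + by-product (K = 3.00, k = 37.0 M⁻¹ min⁻¹)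

Midnight lies 5.8 percentage points below the forecast; at the end of its feed it holds 0.0703 M of decomposed reagent, more than winter's 0.0213 M at that time. Neither flask has come to rest. At ten times the time, the fade slope takes winter from 27.2% to 3.44%, against a simulated 3.30%. It takes midnight from 14.2% to 3.08%, against a simulated 2.98%. Winter's lead over midnight, 13 points at 4.0 h, shrinks to 0.32 points after 40.0 h.

The runs stem from a simulated flask on assumed constants; the scatter is artificial.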